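The numbers in the tables were computed for an exercise, and the scatter is random.

Time is the budget: each flask gets 2.5 min, and the one run so far, oak, stopped at 30.0 s.

| flask | substrate | gas | remark | time |
|---|---|---|---|---|
| oak | 2.2 mM | 0.099 mM (held) | run made earlier |  |
| amber | 1.2 mM | 0.099 mM (held) |  | 2.5 min |
| ochre | 8.0 mM | 0.099 mM (held) |  | 2.5 min |
| green | 0.60 mM | 0.099 mM (held) |  | 2.5 min |
| violet | 2.0 mM | 0.099 mM (held) |  | 2.5 min |
| grey | 4.0 mM | 0.099 mM (held) |  | 2.5 min |

oak run (percent of the substrate charged): time / s: target / % = 10.0: 9.2; 12.0: 11.6; 15.0: 14.0; 20.0: 21.0; 25.0: 25.8; 30.0: 29.6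

(standard deviation of a reading: 0.5 percentage points)

- at the start none of the gas is in solution
- a reading or a percentage of target counts all its forms, free or not

* the flasks put in order of amount of target, in percent of the substrate charged, best first, at 2.5 min (amber / ochre / green / violet / grey)
* the amount of target, in percent of the substrate charged of the flask you put first, at 2.5 min
* the amount of target, in percent of the substrate charged of the flask you put last, at 2.5 min

By its last reading, oak held 0.651 mM of target, more than the saturation level of gas, 0.099 mM. So if gas goes into target, it must be refilled, and I assume a refill that takes no notice of the charge. I reckon two extreme flasks, by what is left.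

In the first, gas supply is the rate-limiting step. Oak's slope between its first and last readings gives a fixed rate, and that rate over the time gives a fixed amount:

rate = 0.0224 mM s⁻¹

delivery = rate × time = 3.37 mM

This delivery is the target this extreme flask receives in the time, up to its charge. Ochre then has 57.9 % of its charge not yet target.

In the second, substrate simply decays at first order. The same readings give:

k = 0.0127 s⁻¹

fraction left = exp(−k × time) = 14.8 %, in every flask

With the two steps in series, I take the lower of the two yields as my estimate. Ochre gets 42.1 %, lower than 85.2 %. Grey gets 84.2 %, almost at the crossing. The delivery exceeds the charge of green, of amber and of violet, so my estimate for these flasks stays at 85.2 %, and it does not rank them.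

The forecast says green > amber > violet > grey > ochre, with top 97 % (80 % to 100 %) and low 45 % (36 % to 75 %), on the ground that “Percent yield should therefore fall as substrate loading rises”. Its low is above my 42.1 %.

The flasks give violet > amber > grey > green > ochre, with violet at 95.1 % and ochre at 45.3 %. Green gives 85.1 %.

    partner + intermediate → target (k = 13700 M⁻¹ s⁻¹)
    substrate → intermediate (k = 0.0238 s⁻¹)
    crystals ⇌ target, rate k3*(cs3 - [target]) while solid is left; crystals form when [target] > cs3 (solubility = 0.0570 mM, k = 1.28 s⁻¹)
    gas ⇌ partner, rate k4*(csat - [partner]) (kL = 0.246 s⁻¹)
    partner + target → over-reaction product (k = 105 M⁻¹ s⁻¹)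

Ochre's 45.3 % stands against my 42.1 %, and it still holds 51.8 % as intermediate, with partner at 4.27 × 10⁻⁴ mM. The neighbour is the same flask with 20 mM of substrate. The same delivery gives it 16.9 %. The neighbour gives 18.2 % of target, and its intermediate holds 79.0 %.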